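The target is disconnected at one C(sp3)–C(sp3) bond of this achiral 5-alkylresorcinol dimethyl ether: the bond between the benzylic CH2 on C5 of the 1,3-dimethoxybenzene ring (chain C1) and chain carbon C2. The key step exploits the benzylic activation this ring confers on C1. 3,5-Dimethoxybenzyl bromide, a primary electrophile without β-hydrogens, is alkylated by 9-phenylnonylmagnesium bromide under copper catalysis (Kochi-type coupling), completing the ten-carbon tether between the two arenes in one operation. The precursor pair is thus a benzylic bromide and a Grignard reagent made in situ from (9-bromononyl)benzene, itself obtained from commercial 9-phenylnonan-1-ol by Appel bromination.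

Key step: step 2

Remark: the target has no stereocentre and no stereogenic double bond, so it is achiral and no stereocontrol is needed; 9-phenylnonan-1-ol and 3,5-dimethoxybenzyl bromide are taken as catalogue compounds.

Step 1
Reactants: 1 9-phenylnonan-1-ol
Product: 2 (9-bromononyl)benzene
Conditions: CBr4 (1.2 equiv), PPh3 (1.25 equiv), CH2Cl2, 0 °C to rt; filtration through silica (hexanes), then short-path distillation
Reagents that add atoms: carbon tetrabromide, BrC(Br)(Br)Br
Why: Appel reaction: the primary alcohol is activated as an alkoxyphosphonium ion and displaced by bromide in an SN2 step; the unfunctionalised chain and phenyl ring offer no competing site.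

Step 2
Reactants: 2 (9-bromononyl)benzene; 3 3,5-dimethoxybenzyl bromide (1-(bromomethyl)-3,5-dimethoxybenzene)
Product: 5 1,3-dimethoxy-5-(10-phenyldecyl)benzene, via 9-phenylnonylmagnesium bromide 4 (not isolated)
Conditions: Mg turnings (I2 cat.), THF, 40 °C, slow addition of 2; then slow addition of the Grignard solution (1.2 equiv) to 3 and Li2CuCl4 (3 mol %), THF, −20 °C to rt; aq NH4Cl
Reagents that add atoms: none
Why: Magnesium inserts into the primary C–Br bond of 2 to give Grignard 4, which transmetalates to copper to form an alkylcuprate; SN2-type oxidative addition of the cuprate to the benzylic C–Br bond of 3 gives a Cu(III) alkyl(benzyl) species, and reductive elimination forms the bond between the benzylic CH2 on the dimethoxyphenyl ring and C1 of the nonyl chain. The closest known reaction type is the Kochi copper-catalysed coupling of Grignard reagents with primary alkyl and benzyl halides (Li2CuCl4, a Kumada-type sp3–sp3 coupling), a standard way to make 5-alkylresorcinol ethers. No ring is closed and no stereocentre is created. The selectivity needed is cross-coupling over homocoupling by bromine–magnesium exchange; it should be secured by the high rate of cuprate attack on the unhindered benzylic bromide, by the absence of β-hydrogens on the benzyl partner, and by slow addition of 4 to 3 plus catalyst at low temperature. The aryl methyl ethers and both arenes are inert to the Grignard reagent and the cuprate.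

Compound list
1 | 9-phenylnonan-1-ol | OCCCCCCCCCc1ccccc1 | starting material
2 | (9-bromononyl)benzene | BrCCCCCCCCCc1ccccc1 | intermediate
3 | 3,5-dimethoxybenzyl bromide (1-(bromomethyl)-3,5-dimethoxybenzene) | COc1cc(CBr)cc(OC)c1 | starting material
4 | 9-phenylnonylmagnesium bromide | Br[Mg]CCCCCCCCCc1ccccc1 | intermediate (not isolated)
5 | 1,3-dimethoxy-5-(10-phenyldecyl)benzene | COc1cc(CCCCCCCCCCc2ccccc2)cc(OC)c1 | target

Total step count: 2
Longest linear sequence: 2 steps (1 → 2 → 5)

Steps most likely to fail (the route has only two steps, so both are ranked):

1. Step 2 (key step). The risk is that bromine–magnesium exchange between the alkyl Grignard and the benzylic bromide outruns the copper cycle, so that homocoupling of each partner (Wurtz-type) replaces cross-coupling; Wurtz coupling during magnesium insertion into 2 would lower the titre of 4 as well. The fallback forms the same bond as an olefin and sets out from compound 2. Heating 2 with PPh3 in MeCN at reflux should give (9-phenylnonyl)triphenylphosphonium bromide F1. Deprotonation with KOtBu in THF at 0 °C and Wittig reaction of the ylide with commercial 3,5-dimethoxybenzaldehyde (COc1cc(C=O)cc(OC)c1) should give 1,3-dimethoxy-5-(10-phenyldec-1-en-1-yl)benzene F2, expected as a Z-rich E/Z mixture whose geometry is irrelevant. Hydrogenation (H2, 1 atm, Pd/C, EtOAc, rt) saturates the olefin and returns to the route at compound 5.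

2. Step 1. The risk is incomplete separation of phosphorus and polybromomethane residues from the non-polar bromide; such residues would inhibit magnesium insertion in step 2. The fallback sets out from compound 1 and replaces phosphonium activation by sulfonate displacement. TsCl, Et3N and catalytic DMAP in CH2Cl2 (0 °C to rt) should give 9-phenylnonyl 4-methylbenzenesulfonate F3. Finkelstein-type substitution with LiBr in acetone at reflux then returns to the route at compound 2, free of phosphorus and halomethane contaminants.

Further compounds
F1 | step 2 | (9-phenylnonyl)triphenylphosphonium bromide | [Br-].c1ccc(CCCCCCCCC[P+](c2ccccc2)(c2ccccc2)c2ccccc2)cc1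
F2 | step 2 | (Z)-1,3-dimethoxy-5-(10-phenyldec-1-en-1-yl)benzene (major isomer of the expected E/Z mixture) | COc1cc(/C=C\CCCCCCCCc2ccccc2)cc(OC)c1
F3 | step 1 | 9-phenylnonyl 4-methylbenzenesulfonate | Cc1ccc(S(=O)(=O)OCCCCCCCCCc2ccccc2)cc1
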